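Assumption: 3,3-dimethylpent-4-enal is taken as a catalogue compound. All other starting materials are bulk chemicals.

## Retrosynthetic overview
- Both pyrrole rings are cut last and together. A twofold Fischer indolisation with 3,3-dimethylpent-4-enal brings in both 1,1-dimethylallyl groups, and the two N–N units come from a twofold C–N coupling on a dibromide core.
- The bond from the quaternary carbon to the styryl group is cut to an exocyclic methylene compound plus a β-nitrostyrene. In the forward sense this is H-atom transfer followed by radical addition–elimination, anti to the neighbouring aryl group.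
- The methylene compound comes from a 2-aryl-4-methylcyclohex-3-enone. That ketone is cut by one carbon to 3-methylcyclopent-2-enone plus an aryldiazomethane. This is the key step: a ring expansion by 1,2-vinyl shift that sets the benzylic stereocenter.
- Both aryl units come from 4-bromobenzaldehyde, made from 1,4-dibromobenzene.
- Ring order: the benzene rings are bought, the cyclohexene is made next from the five-membered ring, and the two pyrrole rings are made last in one operation.

## Route

Step 1
Reactants: 1 1,4-dibromobenzene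
Product: 3 4-bromobenzaldehyde, via (4-bromophenyl)lithium 2 (not isolated)
Conditions: n-BuLi (1.0 equiv), THF, −78 °C; DMF, −78 °C to rt; H2O
Reagents that add atoms: N,N-dimethylformamide, CN(C)C=O
Why: Bromine–lithium exchange followed by formylation with DMF (Bouveault-type aldehyde synthesis) stops cleanly at one C–Br bond at −78 °C with one equivalent of n-BuLi, and no stereocenter is formed.

Step 2
Reactants: 3 4-bromobenzaldehyde
Product: 4 (E)-(4-bromobenzylidene)hydrazine
Conditions: N2H4·H2O (5 equiv), EtOH, rt
Reagents that add atoms: hydrazine, NN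
Why: This is a plain carbonyl condensation (hydrazone formation) in which the large excess of hydrazine suppresses the azine, and no stereocenter is formed.

Step 3
Reactants: 4 (E)-(4-bromobenzylidene)hydrazine; 5 3-methylcyclopent-2-en-1-one
Product: 7 (S)-2-(4-bromophenyl)-4-methylcyclohex-3-en-1-one, via 1-bromo-4-(diazomethyl)benzene 6 (not isolated)
Conditions: MnO2, CH2Cl2, 0 °C, filter; add cold to 5, Sc(OTf)3 (10 mol %), C3-symmetric 1,1,1-tris(4-isopropyl-4,5-dihydrooxazol-2-yl)ethane (12 mol %, ligand enantiomer chosen to give S), 4 Å MS, toluene, −78 to −40 °C; pH 7 buffer; use at once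
Reagents that add atoms: none
Why: Proposed new method: the chiral trivalent scandium Lewis acid binds the enone oxygen and the diazo carbon adds 1,2 on one face (the β-methyl group blocks 1,4-attack), then the β-oxido diazonium ion loses N2 with antiperiplanar 1,2-shift of the sp2 ring carbon (a better migrating group than the ring CH2 because it bridges through its π bond), which forms the six-membered β,γ-enone, the C–aryl bond and the benzylic stereocenter in one operation; the closest known reactions are the Sc(OTf)3/oxazoline-catalysed enantioselective insertion of aryldiazomethanes into saturated cycloalkanones and the Lewis-acid-promoted diazomethane homologation of enones by vinyl shift (Büchner–Curtius–Schlotterbeck or Tiffeneau–Demjanov type).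

Step 4
Reactants: 7 (S)-2-(4-bromophenyl)-4-methylcyclohex-3-en-1-one
Product: 8 (R)-1-bromo-4-(3-methyl-6-methylidenecyclohex-2-en-1-yl)benzene
Conditions: Zn, CH2Br2, TiCl4, THF/CH2Cl2, 0 °C to rt
Reagents that add atoms: dibromomethane, BrCBr
Why: The Takai–Lombardo methylenation uses a non-basic gem-dimetallic titanium methylidene equivalent, so the acidic α-stereocenter is not epimerised and the β,γ-alkene is not drawn into conjugation as it would be with a Wittig ylide (the descriptor changes from S to R only through the priority rules).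

Step 5
Reactants: 3 4-bromobenzaldehyde; 9 nitromethane
Product: 10 (E)-1-bromo-4-(2-nitroethenyl)benzene
Conditions: NH4OAc, AcOH, 100 °C
Reagents that add atoms: none
Why: The Henry (nitroaldol) condensation with dehydration in the flask gives the conjugated E-nitroalkene under thermodynamic control.

Step 6
Reactants: 8 (R)-1-bromo-4-(3-methyl-6-methylidenecyclohex-2-en-1-yl)benzene; 10 (E)-1-bromo-4-(2-nitroethenyl)benzene
Product: 11 1-bromo-4-[(1R,6S)-6-[(E)-2-(4-bromophenyl)ethenyl]-3,6-dimethylcyclohex-2-en-1-yl]benzene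
Conditions: Fe(acac)3 (30 mol %), PhSiH3 (2.5 equiv), 10 (2 equiv), EtOH, 60 °C
Reagents that add atoms: none
Why: Metal-hydride hydrogen-atom transfer (Mukaiyama-type reductive olefin coupling) delivers H to the exposed CH2 of the 1,1-disubstituted alkene faster than to the trisubstituted ring alkene, and the tertiary radical then adds to the nitro-bearing carbon of 10 on the face anti to the neighbouring aryl group and expels NO2 (radical addition–elimination), which sets the quaternary center with styryl trans and methyl cis to aryl and gives the E-alkene.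

Step 7
Reactants: 11 1-bromo-4-[(1R,6S)-6-[(E)-2-(4-bromophenyl)ethenyl]-3,6-dimethylcyclohex-2-en-1-yl]benzene
Product: 12 (1R,6S)-1-{4-[2-(diphenylmethylidene)hydrazinyl]phenyl}-6-[(E)-2-{4-[2-(diphenylmethylidene)hydrazinyl]phenyl}ethenyl]-3,6-dimethylcyclohex-2-ene
Conditions: Ph2C=NNH2 (2.3 equiv), Pd(OAc)2 (5 mol %), BINAP (7.5 mol %), NaOtBu (2.8 equiv), toluene, 80 °C
Reagents that add atoms: benzophenone hydrazone, NN=C(c1ccccc1)c1ccccc1
Why: The twofold Buchwald–Hartwig C–N coupling of aryl bromides with benzophenone hydrazone as a mono-protected hydrazine is general, the internal alkenes are poor Heck partners, and both stereocenters are untouched.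

Step 8
Reactants: 12 (1R,6S)-1-{4-[2-(diphenylmethylidene)hydrazinyl]phenyl}-6-[(E)-2-{4-[2-(diphenylmethylidene)hydrazinyl]phenyl}ethenyl]-3,6-dimethylcyclohex-2-ene; 13 3,3-dimethylpent-4-enal
Product: 15 5-[(1R,6S)-3,6-dimethyl-6-{(E)-2-[3-(2-methylbut-3-en-2-yl)-1H-indol-5-yl]ethenyl}cyclohex-2-en-1-yl]-3-(2-methylbut-3-en-2-yl)-1H-indole, via bis(enal arylhydrazone) 14 (not isolated)
Conditions: 13 (3 equiv), TsOH·H2O (4 equiv), EtOH, 70 °C, argon, 2–3 h
Reagents that add atoms: none
Why: Acid-promoted hydrazone exchange followed by a twofold Fischer indole synthesis can only give 5-substituted indoles from para-substituted arylhydrazones, and the aldehyde CH2 becomes C3, so each new pyrrole ring carries the 1,1-dimethylallyl group at C3 and H at C2 while no stereocenter is touched.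

## Compound list
1 | 1,4-dibromobenzene | Brc1ccc(Br)cc1 | starting material
2 | (4-bromophenyl)lithium | [Li]c1ccc(Br)cc1 | intermediate
3 | 4-bromobenzaldehyde | O=Cc1ccc(Br)cc1 | intermediate
4 | (E)-(4-bromobenzylidene)hydrazine | N/N=C/c1ccc(Br)cc1 | intermediate
5 | 3-methylcyclopent-2-en-1-one | CC1=CC(=O)CC1 | starting material
6 | 1-bromo-4-(diazomethyl)benzene | [N-]=[N+]=Cc1ccc(Br)cc1 | intermediate
7 | (S)-2-(4-bromophenyl)-4-methylcyclohex-3-en-1-one | O=C1CCC(C)=C[C@H]1c1ccc(Br)cc1 | intermediate
8 | (R)-1-bromo-4-(3-methyl-6-methylidenecyclohex-2-en-1-yl)benzene | C=C1CCC(C)=C[C@H]1c1ccc(Br)cc1 | intermediate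
9 | nitromethane | C[N+](=O)[O-] | starting material
10 | (E)-1-bromo-4-(2-nitroethenyl)benzene | O=[N+]([O-])/C=C/c1ccc(Br)cc1 | intermediate
11 | 1-bromo-4-[(1R,6S)-6-[(E)-2-(4-bromophenyl)ethenyl]-3,6-dimethylcyclohex-2-en-1-yl]benzene | Brc1ccc(/C=C/[C@]2(C)CCC(C)=C[C@H]2c2ccc(Br)cc2)cc1 | intermediate
12 | (1R,6S)-1-{4-[2-(diphenylmethylidene)hydrazinyl]phenyl}-6-[(E)-2-{4-[2-(diphenylmethylidene)hydrazinyl]phenyl}ethenyl]-3,6-dimethylcyclohex-2-ene | c1ccc(cc1)C(c1ccccc1)=NNc1ccc(/C=C/[C@]2(C)CCC(C)=C[C@H]2c2ccc(NN=C(c3ccccc3)c3ccccc3)cc2)cc1 | intermediate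
13 | 3,3-dimethylpent-4-enal | C=CC(C)(C)CC=O | starting material
14 | bis[(E)-3,3-dimethylpent-4-enylidene] hydrazone of the (1R,6S) bis(4-hydrazinylphenyl) core | C=CC(C)(C)C/C=N/Nc1ccc(/C=C/[C@]2(C)CCC(C)=C[C@H]2c2ccc(N/N=C/CC(C)(C)C=C)cc2)cc1 | intermediate
15 | 5-[(1R,6S)-3,6-dimethyl-6-{(E)-2-[3-(2-methylbut-3-en-2-yl)-1H-indol-5-yl]ethenyl}cyclohex-2-en-1-yl]-3-(2-methylbut-3-en-2-yl)-1H-indole | C=CC(C)(C)c1c[nH]c2ccc(/C=C/[C@]3(C)CCC(C)=C[C@H]3c3ccc4[nH]cc(C(C)(C)C=C)c4c3)cc12 | target

## Step count and risks
Total steps: 8. Longest linear sequence: 7 (steps 1, 2, 3, 4, 6, 7, 8).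

**Step 3 (the new ring expansion).**
- The conjugated carbonyl is less electrophilic than a saturated ketone.
- Epoxide formation or shift of the ring CH2 may compete with the vinyl shift.
- Ketone 7 can racemise or slip into conjugation.

The fallback sets out from 3 and 5 and comes back at 8, using the known seleno-pinacol ring enlargement instead of diazo chemistry. Aldehyde 3 is treated with PhSeH and ZnCl2 to give the selenoacetal 1-bromo-4-[bis(phenylselanyl)methyl]benzene F1. Selenium–lithium exchange (n-BuLi, THF, −78 °C) gives [(4-bromophenyl)(phenylselanyl)methyl]lithium F2. This adds 1,2 to 5 to give 1-[(4-bromophenyl)(phenylselanyl)methyl]-3-methylcyclopent-2-en-1-ol F3. AgBF4 in CH2Cl2 then removes the selenide and triggers the vinyl shift to racemic 2-(4-bromophenyl)-4-methylcyclohex-3-en-1-one F4. The conditions of step 4 give racemic 1-bromo-4-(3-methyl-6-methylidenecyclohex-2-en-1-yl)benzene F5. This stable hydrocarbon is resolved by supercritical-fluid chromatography on a chiral phase to give 8.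

**Step 6 (quaternary center).**
- Hydrogen-atom transfer to the ring alkene or to the product styrene may compete.
- The nitroalkene may be reduced.
- The alkene may isomerise, and the facial selectivity may be only modest.

The fallback sets out from 7 (and 3) and comes back at 11. It leaves hydride chemistry for a photoredox radical generated from an alcohol. MeMgBr/CeCl3 (THF, −78 °C) adds to 7 to give (1S,2S)-2-(4-bromophenyl)-1,4-dimethylcyclohex-3-en-1-ol F6. Methyl chlorooxoacetate with Et3N/DMAP gives the mixed methyl oxalate F7, and CsOH gives the cesium oxalate F8. Separately, a Horner–Wadsworth–Emmons reaction of 3 with diethyl (phenylsulfonyl)methylphosphonate and NaH gives (E)-1-bromo-4-[2-(phenylsulfonyl)ethenyl]benzene F9. Irradiating F8 and F9 with [Ir(dF(CF3)ppy)2(dtbbpy)]PF6 (blue LED, DME/DMF) releases the same tertiary radical by double decarboxylation. The radical adds anti to the aryl group and expels sulfinate to give 11.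

**Step 8 (twofold Fischer indolisation).**
- The acid may move the tert-prenyl group from C3 to C2.
- The acid may protonate the electron-rich styrene.
- The sigmatropic step is hindered by the neighbouring quaternary carbon.

The fallback sets out from 11 and comes back at 15, under neutral to basic palladium conditions without any hydrazine. Twofold amination of 11 with NH3 in dioxane (Pd2(dba)3, a Josiphos-type ligand, NaOtBu) gives the bis-aniline 4-[(1R,6S)-6-[(E)-2-(4-aminophenyl)ethenyl]-3,6-dimethylcyclohex-2-en-1-yl]aniline F10. Ortho-iodination (N-iodosuccinimide, MeCN, 0 °C, para positions blocked) gives the bis(2-iodoaniline) F11. Annulation with 13 (Pd(OAc)2, DABCO, DMF, 85 °C) proceeds by enamine formation and then an intramolecular Heck reaction, and closes both pyrrole rings to give 15.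

Further compounds
F1 | step 3 | 1-bromo-4-[bis(phenylselanyl)methyl]benzene | Brc1ccc(C([Se]c2ccccc2)[Se]c2ccccc2)cc1
F2 | step 3 | [(4-bromophenyl)(phenylselanyl)methyl]lithium | [Li]C([Se]c1ccccc1)c1ccc(Br)cc1
F3 | step 3 | 1-[(4-bromophenyl)(phenylselanyl)methyl]-3-methylcyclopent-2-en-1-ol (racemic diastereomer mixture) | CC1=CC(O)(C([Se]c2ccccc2)c2ccc(Br)cc2)CC1
F4 | step 3 | racemic 2-(4-bromophenyl)-4-methylcyclohex-3-en-1-one | O=C1CCC(C)=CC1c1ccc(Br)cc1
F5 | step 3 | racemic 1-bromo-4-(3-methyl-6-methylidenecyclohex-2-en-1-yl)benzene | C=C1CCC(C)=CC1c1ccc(Br)cc1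
F6 | step 6 | (1S,2S)-2-(4-bromophenyl)-1,4-dimethylcyclohex-3-en-1-ol | C[C@]1(O)CCC(C)=C[C@H]1c1ccc(Br)cc1
F7 | step 6 | (1S,2S)-2-(4-bromophenyl)-1,4-dimethylcyclohex-3-en-1-yl methyl oxalate | C[C@]1(OC(=O)C(=O)OC)CCC(C)=C[C@H]1c1ccc(Br)cc1
F8 | step 6 | cesium (1S,2S)-2-(4-bromophenyl)-1,4-dimethylcyclohex-3-en-1-yl oxalate | C[C@]1(OC(=O)C(=O)[O-])CCC(C)=C[C@H]1c1ccc(Br)cc1.[Cs+]
F9 | step 6 | (E)-1-bromo-4-[2-(phenylsulfonyl)ethenyl]benzene | O=S(=O)(/C=C/c1ccc(Br)cc1)c1ccccc1
F10 | step 8 | 4-[(1R,6S)-6-[(E)-2-(4-aminophenyl)ethenyl]-3,6-dimethylcyclohex-2-en-1-yl]aniline | Nc1ccc(/C=C/[C@]2(C)CCC(C)=C[C@H]2c2ccc(N)cc2)cc1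
F11 | step 8 | 4-[(1R,6S)-6-[(E)-2-(4-amino-3-iodophenyl)ethenyl]-3,6-dimethylcyclohex-2-en-1-yl]-2-iodoaniline | Nc1ccc(/C=C/[C@]2(C)CCC(C)=C[C@H]2c2ccc(N)c(I)c2)cc1I
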